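## The problem

The target, (3R,4R)-4,7-bis(4-hydroxyphenyl)-4,6-dimethoxy-1-oxaspiro[2.4]hept-6-en-5-one (24), is a cyclopent-2-enone. It is numbered here C1 (carbonyl), C2 (methoxy-bearing alkene carbon), C3 (aryl-bearing alkene carbon), C4 (spiro carbon carrying the oxirane oxygen and the oxirane CH2) and C5 (carrying a methoxy group and the second aryl ring). C4 and C5 are adjacent, fully substituted, oxygenated stereocentres, with the oxirane oxygen on C4 trans to the methoxy group on C5. Neither carries hydrogen, so neither can be corrected by epimerisation and both C–O bonds must be made with absolute control. Because the two centres are neighbours, a stereospecific anti addition of two oxygens across a C4=C5 alkene of fixed geometry lets one reagent-controlled event set both, after which C4 controls C5. The ring is best closed last at C2=C3: C2 is the only enolisable carbon of a methoxymethyl ketone and C3 is an aryl ketone carbon without α-hydrogen. The fragile parts are the spiro-oxirane (acid, nucleophiles), the enol-ether enone, and the tertiary benzylic methyl ether at C5, which sits para to a phenol and can be lost through a quinone methide once phenoxide is free. The enabling feature is that C4 bears an oxygen and a CH2–O arm while C5 bears an oxygen anti to it, which is the pattern of a 2,3-epoxy alcohol opened at its benzylic carbon. The stereochemical problem therefore reduces to face selection on an achiral tetrasubstituted allylic alcohol.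

## Retrosynthesis

24 from 23: the two phenols are released last from triisopropylsilyl ethers. Buffered fluoride keeps the phenols protonated, so the C5 methyl ether is never para to a phenoxide. Nothing else changes, and the forward step only has to spare the oxirane and the enone.

23 from 21 (through aldol adduct 22): the C2=C3 bond is cut by aldol condensation. A cut at C1–C5 or C3–C4 would form a bond to a quaternary stereocentre on the ring; the C2=C3 cut touches neither stereocentre. Diketone 21 is acyclic and has a single enolisable site and a single reachable electrophile. The forward step needs a base that leaves the oxirane and the silyl ethers alone.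

21 from 19 (through bis-ozonide 20): both ketones are masked as 1,1-disubstituted alkenes. Free ketones could not be carried earlier: an enone would not undergo directed epoxidation, and a ketone next to either epoxide carbon would change the regiochemistry of opening. Both alkenes are unveiled in one ozonolysis.

19 from 15 (through 16, 17 and 18): the spiro-oxirane is the C4 oxygen closed onto its own CH2OH arm. The primary hydroxyl of 15 is sulfonylated (16) and displaced by the tertiary alkoxide (17), so the C4–O bond is never broken. The same base removes the pivalate from the C5 aryl ring (18), and the phenol is re-silylated (19). The ester is needed only while the C5–O bonds are made, and a base-labile ester would be a liability in the aldol step.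

15 from 14: the C5–OMe bond is cut back to the oxirane. Opening a 2,3-epoxy alcohol at its tertiary, benzylic and allylic carbon with inversion gives the anti O/OMe relation and leaves C4 untouched. The forward step asks for attack at C5 only and for backside attack, which is why the C5 aryl ring carries an acyloxy group and not a silyloxy group at this stage.

14 from 13: both C–O bonds of the oxirane are cut. This removes both stereocentres at once and leaves an achiral triene alcohol. The forward step is a titanium–tartrate epoxidation that must choose one face, choose the central alkene over the two flanking ones, and deliver a product that does not ionise at C5. The alkene must have the hydroxymethyl group cis to the aryl ring, which is the E isomer by the sequence rules.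

13 from 10 and 12: the C5–aryl bond is cut to an alkenyl iodide and an arylboronate. This lets the C5 aryl ring enter late with its own ester protecting group, and the coupling retains the alkene geometry.

10 from 4 and 7 (through 8 and 9): the C4–vinyl bond and the C5–I bond are cut back to an alkynol. Alkoxide-directed anti-carbomagnesiation puts the vinyl group on the proximal alkyne carbon and magnesium on the distal one inside a five-membered chelate, so regiochemistry and geometry follow from the mechanism. The neighbouring option, syn-diboration of an aryl alkynol followed by two couplings, would have to distinguish two similar C–B bonds in the first coupling.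

4 from 2 and 3, 2 from 1, 7 from 6 and 5, 12 from 11: a Sonogashira coupling, an allylic etherification, a ketone-to-vinyl-bromide conversion and two phenol protections lead back to commercial materials.

## Roads not taken

Alternative 1: the C4–C5 bond would be made by a benzilic-ester ring contraction of the six-membered trione A1. Methoxide adds to the carbonyl next to the quaternary carbon, that carbon shifts to the neighbouring carbonyl, and the cyclopentenone A2 results with the attacked carbon expelled as a methyl ester on C4. The merits are real: the whole carbon skeleton with both aryl rings comes from one six-membered ring, the ring and the C4 quaternary centre form in one step, and the route is probably shorter in C–C bond constructions than the chosen one. The weak points are three. A1 has two adjacent ketones that can both accept methoxide, and the wrong choice gives a different contraction. A1 already contains the C5 stereocentre, for which no general reagent-controlled method is at hand. The C4/C5 relative configuration depends on a conformational preference in the shift that cannot be predicted with confidence. Afterwards the ester must be reduced next to an enone carbonyl and closed to the oxirane. The chosen plan is longer, but sets absolute configuration by a catalyst and relative configuration by alkene geometry and a stereospecific opening.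

Alternative 2: the C4–C5 and C5–OMe bonds would form together when the diazoketone A3, with methanol and under Rh2(OAc)4 and a chiral phosphoric acid, gives an oxonium ylide that adds to the chloromethyl ketone carbonyl of the diketone A4, giving A5. This is the most convergent road. A5 is the chlorohydrin counterpart of diketone 21 and would be reached in a fraction of the steps, with both stereocentres made catalytically in one operation; in step economy it is clearly better. Against it, everything rests on one step that has to be selective in four ways at once: between the two ketone carbonyls of A4, against simple O–H insertion, and in both relative and absolute configuration while forming two adjacent tetrasubstituted carbons. Such trapping is established for aldehydes and strongly activated ketones with aryldiazoacetates, not for a diazoketone with an unsymmetrical 1,2-diketone. The chosen plan pays with length for stereocontrol elements that are each established on their own.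

Alternative 3: the ring would be built first by a cobalt-mediated Pauson–Khand reaction of the ynol ether A6 (as its complex formed with Co2(CO)8) with the parent allene A7 under carbon monoxide. This forms C3–C4, C5–C1 and C1–C2 and gives the methylenecyclopentenone A8. It reaches the carbocycle in the fewest steps and places the methoxy and aryl groups on C2 and C3 directly. Its weak points lie after the key step. Neither stereocentre is made in it. C5 would need sequential arylation and oxygenation at a carbon that is both α to the ketone and allylic, in a dienone prone to tautomerise to a hydroxyfulvene. The oxirane would come from epoxidation of an exocyclic 1,1-disubstituted alkene, a poor substrate class for enantioselective epoxidation, with its relation to C5 left to substrate bias. The chosen plan sets both centres on an acyclic alkene before the ring exists and closes the ring by a reaction that cannot disturb them.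

Key step: step 8

Assumption: the ring numbering C1–C5 defined above is carried back onto all acyclic precursors, and 4-(4,4,5,5-tetramethyl-1,3,2-dioxaborolan-2-yl)phenol (11) is taken as a commercial material.

## Route

Step 1
Reactants: 1 2,3-dibromoprop-1-ene
Product: 2 2-bromo-3-methoxyprop-1-ene
Conditions: NaOMe, MeOH, 0 °C → rt
Reagents that add atoms: sodium methoxide, [Na+].[O-]C
Why: Williamson-type SN2 displacement of the allylic bromide; the vinylic bromide is inert to substitution.

Step 2
Reactants: 2 2-bromo-3-methoxyprop-1-ene; 3 prop-2-yn-1-ol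
Product: 4 4-(methoxymethyl)pent-4-en-2-yn-1-ol
Conditions: Pd(PPh3)2Cl2 (2 mol %), CuI (4 mol %), Et3N, THF, rt → 40 °C
Reagents that add atoms: none
Why: Sonogashira coupling of a vinyl bromide with a terminal alkyne; the free propargylic hydroxyl and the allylic methyl ether are spectators.

Step 3
Reactants: 5 1-(4-hydroxyphenyl)ethan-1-one
Product: 6 1-[4-(triisopropylsilyloxy)phenyl]ethan-1-one
Conditions: TIPSCl, imidazole, DMF, rt
Reagents that add atoms: triisopropylsilyl chloride, CC(C)[Si](Cl)(C(C)C)C(C)C
Why: Phenol silylation; the aryl triisopropylsilyl ether is chosen because it should withstand Grignard reagents, aqueous phosphate, cold methoxide and KOtBu later on.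

Step 4
Reactants: 6 1-[4-(triisopropylsilyloxy)phenyl]ethan-1-one
Product: 7 1-(1-bromoethenyl)-4-(triisopropylsilyloxy)benzene
Conditions: P(OPh)3, Br2, CH2Cl2, −60 °C; then Et3N and 6, −60 °C → reflux
Reagents that add atoms: bromine (used as its adduct with P(OPh)3), BrBr
Why: Conversion of an aryl methyl ketone into the vinyl bromide with the triphenyl phosphite–bromine reagent: O-phosphonium activation, bromide addition and amine-mediated elimination; the silyl ether is protected from HBr by the amine.

Step 5
Reactants: 4 4-(methoxymethyl)pent-4-en-2-yn-1-ol; 7 1-(1-bromoethenyl)-4-(triisopropylsilyloxy)benzene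
Product: 10 (2Z)-3-iodo-4-(methoxymethyl)-2-{1-[4-(triisopropylsilyloxy)phenyl]ethenyl}penta-2,4-dien-1-ol, via vinylmagnesium bromide 8 (not isolated), via oxamagnesacycle 9 (not isolated)
Conditions: 7, Mg, THF, rt → 40 °C; 4, i-PrMgCl (1.0 equiv), THF, 0 °C, then the Grignard solution (2.5 equiv), THF/toluene, 70 °C; I2, THF, −40 → 0 °C; aq. Na2S2O3
Reagents that add atoms: iodine, II
Why: Alkoxide-directed anti-carbomagnesiation of a 2-alkyn-1-ol: the vinyl group is delivered to the alkyne carbon next to the CH2O arm (future C4) and magnesium ends on the distal carbon (future C5) in a five-membered chelate, so magnesium is cis to the CH2O group. Iodinolysis with retention then gives the iodide cis to the hydroxymethyl group, which fixes the alkene geometry used in the key step.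

Step 6
Reactants: 11 4-(4,4,5,5-tetramethyl-1,3,2-dioxaborolan-2-yl)phenol
Product: 12 4-(4,4,5,5-tetramethyl-1,3,2-dioxaborolan-2-yl)phenyl 2,2-dimethylpropanoate
Conditions: PivCl, Et3N, DMAP (cat.), CH2Cl2, 0 °C → rt
Reagents that add atoms: pivaloyl chloride, CC(C)(C)C(Cl)=O
Why: Phenol acylation; the pivaloyloxy group is only a weak donor, so the C5 aryl ring will not stabilise a benzylic cation in steps 8 and 9, and the hindered ester should survive aqueous phosphate.

Step 7
Reactants: 10 (2Z)-3-iodo-4-(methoxymethyl)-2-{1-[4-(triisopropylsilyloxy)phenyl]ethenyl}penta-2,4-dien-1-ol; 12 4-(4,4,5,5-tetramethyl-1,3,2-dioxaborolan-2-yl)phenyl 2,2-dimethylpropanoate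
Product: 13 4-[(2E)-1-hydroxy-4-(methoxymethyl)-2-{1-[4-(triisopropylsilyloxy)phenyl]ethenyl}penta-2,4-dien-3-yl]phenyl 2,2-dimethylpropanoate (hydroxymethyl cis to the pivaloyloxyphenyl ring)
Conditions: Pd(dppf)Cl2 (5 mol %), K3PO4, THF/H2O (10:1), 50 °C
Reagents that add atoms: none
Why: Suzuki–Miyaura coupling of an alkenyl iodide proceeds with retention, so the aryl ring takes the place of iodine cis to the hydroxymethyl group; the reactive C–I bond allows 50 °C, where the pivalate and the silyl ether should hold.

Step 8
Reactants: 13 4-[(2E)-1-hydroxy-4-(methoxymethyl)-2-{1-[4-(triisopropylsilyloxy)phenyl]ethenyl}penta-2,4-dien-3-yl]phenyl 2,2-dimethylpropanoate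
Product: 14 [(2R,3R)-3-(3-methoxyprop-1-en-2-yl)-3-[4-(pivaloyloxy)phenyl]-2-{1-[4-(triisopropylsilyloxy)phenyl]ethenyl}oxiran-2-yl]methanol
Conditions: Ti(OiPr)4 (0.3 equiv), D-(−)-diethyl tartrate (0.36 equiv), t-BuOOH (2 equiv, in decane), 4 Å MS, CH2Cl2, −20 °C; non-acidic work-up
Reagents that add atoms: tert-butyl hydroperoxide, CC(C)(C)OO
Why: Katsuki–Sharpless asymmetric epoxidation: the primary alkoxide of 13 and tert-butyl peroxide bind to the dimeric Ti(OiPr)4–tartrate catalyst and the distal peroxide oxygen is passed to the alkene inside that complex. The closest known reaction type is the titanium–tartrate epoxidation of tetrasubstituted primary allylic alcohols. The oxirane closes by concerted, suprafacial oxygen-atom transfer to C4=C5, so both C–O bonds form on one face in one step. Both C4 and C5 are set by the tartrate: natural L-(+)-tartrate gives the 2S epoxy alcohol when the geminal substituent is the lowest-ranked group at the carbinol-bearing carbon, the same ranking holds here, and the 2R centre required for C4 therefore calls for D-(−)-diethyl tartrate. The C4/C5 relative configuration is that of the alkene, fixed in steps 5 and 7. The step needs chemoselectivity for the central alkene, which alone is allylic to the titanium-bound oxygen; the two 1,1-disubstituted alkenes are homoallylic or remote and should react far more slowly. It also needs the product to survive, which is secured by the weakly donating pivaloyloxyaryl ring at C5, by substoichiometric titanium with molecular sieves at −20 °C and by a non-acidic work-up.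

Step 9
Reactants: 14 [(2R,3R)-3-(3-methoxyprop-1-en-2-yl)-3-[4-(pivaloyloxy)phenyl]-2-{1-[4-(triisopropylsilyloxy)phenyl]ethenyl}oxiran-2-yl]methanol
Product: 15 (2R,3S)-3-methoxy-4-(methoxymethyl)-3-[4-(pivaloyloxy)phenyl]-2-{1-[4-(triisopropylsilyloxy)phenyl]ethenyl}pent-4-ene-1,2-diol
Conditions: CSA (10 mol %), MeOH, −20 → 0 °C; Et3N quench
Reagents that add atoms: methanol, CO
Why: Acid-catalysed methanolysis of a 2,3-epoxy alcohol at C5, the only epoxide carbon that is both benzylic and allylic, by backside (borderline SN2) attack of solvent methanol, which inverts C5 and gives the anti O/OMe relation. C4 keeps its oxygen and configuration, and the acyloxyaryl ring keeps the transition state tight enough for inversion.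

Step 10
Reactants: 15 (2R,3S)-3-methoxy-4-(methoxymethyl)-3-[4-(pivaloyloxy)phenyl]-2-{1-[4-(triisopropylsilyloxy)phenyl]ethenyl}pent-4-ene-1,2-diol
Product: 18 4-[(1S)-1-methoxy-2-(methoxymethyl)-1-[(2R)-2-{1-[4-(triisopropylsilyloxy)phenyl]ethenyl}oxiran-2-yl]prop-2-en-1-yl]phenol, via primary tosylate 16 (not isolated), via pivalate spiro-epoxide 17 (not isolated)
Conditions: TsCl (1.05 equiv), Et3N, DMAP (cat.), CH2Cl2, 0 °C → rt; aqueous wash; crude into NaOMe, MeOH, 0 °C → rt; NH4Cl quench
Reagents that add atoms: none
Why: Only the primary hydroxyl is sulfonylated, and the tertiary alkoxide then closes the oxirane by 3-exo-tet Williamson displacement with the C4–O bond intact, so C4 keeps its configuration. Methoxide also transesterifies the aryl pivalate, which has done its work; the mixture is kept cold and quenched promptly so that the phenoxide para to the C5 methyl ether has little time to expel methoxide.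

Step 11
Reactants: 18 4-[(1S)-1-methoxy-2-(methoxymethyl)-1-[(2R)-2-{1-[4-(triisopropylsilyloxy)phenyl]ethenyl}oxiran-2-yl]prop-2-en-1-yl]phenol
Product: 19 (2R)-2-{(1S)-1-methoxy-2-(methoxymethyl)-1-[4-(triisopropylsilyloxy)phenyl]prop-2-en-1-yl}-2-{1-[4-(triisopropylsilyloxy)phenyl]ethenyl}oxirane
Conditions: TIPSCl, imidazole, DMF, rt
Reagents that add atoms: triisopropylsilyl chloride, CC(C)[Si](Cl)(C(C)C)C(C)C
Why: Phenol silylation; both phenols now carry the same base-stable, fluoride-labile group, and any material that lost the other silyl group in step 10 converges here.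

Step 12
Reactants: 19 (2R)-2-{(1S)-1-methoxy-2-(methoxymethyl)-1-[4-(triisopropylsilyloxy)phenyl]prop-2-en-1-yl}-2-{1-[4-(triisopropylsilyloxy)phenyl]ethenyl}oxirane
Product: 21 (1R)-1,3-dimethoxy-1-[4-(triisopropylsilyloxy)phenyl]-1-{(2R)-2-[4-(triisopropylsilyloxy)benzoyl]oxiran-2-yl}propan-2-one, via bis-ozonide 20 (not isolated)
Conditions: O3, CH2Cl2, −78 °C, stopped at first persistent blue; then PPh3, −78 °C → rt
Reagents that add atoms: ozone, [O-][O+]=O
Why: Ozonolysis (cycloaddition, cycloreversion, recombination to 1,2,4-trioxolanes, phosphine reduction) cleaves both 1,1-disubstituted alkenes to ketones and formaldehyde. The oxirane and the silyl ethers are inert, and no stereocentre carries hydrogen.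

Step 13
Reactants: 21 (1R)-1,3-dimethoxy-1-[4-(triisopropylsilyloxy)phenyl]-1-{(2R)-2-[4-(triisopropylsilyloxy)benzoyl]oxiran-2-yl}propan-2-one
Product: 23 (3R,4R)-4,6-dimethoxy-4,7-bis[4-(triisopropylsilyloxy)phenyl]-1-oxaspiro[2.4]hept-6-en-5-one, via aldol adduct 22 (not isolated)
Conditions: KOtBu (1.1 equiv), THF, −20 → 0 °C; NH4Cl quench
Reagents that add atoms: none
Why: Intramolecular aldol condensation: the CH2 of the methoxymethyl ketone is the only enolisable position and the aryl ketone the only carbonyl it can reach, in a 5-(enolexo)-exo-trig closure, followed by E1cB loss of hydroxide to the tetrasubstituted enol-ether enone. Both stereocentres are quaternary and cannot epimerise, and the aryl silyl ethers keep the ketone electrophilic.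

Step 14
Reactants: 23 (3R,4R)-4,6-dimethoxy-4,7-bis[4-(triisopropylsilyloxy)phenyl]-1-oxaspiro[2.4]hept-6-en-5-one
Product: 24 (3R,4R)-4,7-bis(4-hydroxyphenyl)-4,6-dimethoxy-1-oxaspiro[2.4]hept-6-en-5-one
Conditions: TBAF, AcOH (1:1), THF, 0 °C
Reagents that add atoms: none
Why: Fluoride cleavage of the aryl silyl ethers, buffered with acetic acid so that the phenols are released protonated; the oxirane, the enone and the C5 methyl ether should be untouched.

## Compound list

1 | 2,3-dibromoprop-1-ene | BrCC(Br)=C | starting material
2 | 2-bromo-3-methoxyprop-1-ene | COCC(Br)=C | intermediate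
3 | prop-2-yn-1-ol | OCC#C | starting material
4 | 4-(methoxymethyl)pent-4-en-2-yn-1-ol | OCC#CC(=C)COC | intermediate
5 | 1-(4-hydroxyphenyl)ethan-1-one | CC(=O)c1ccc(O)cc1 | starting material
6 | 1-[4-(triisopropylsilyloxy)phenyl]ethan-1-one | CC(=O)c1ccc(O[Si](C(C)C)(C(C)C)C(C)C)cc1 | intermediate
7 | 1-(1-bromoethenyl)-4-(triisopropylsilyloxy)benzene | C=C(Br)c1ccc(O[Si](C(C)C)(C(C)C)C(C)C)cc1 | intermediate
8 | {1-[4-(triisopropylsilyloxy)phenyl]ethenyl}magnesium bromide | C=C([Mg]Br)c1ccc(O[Si](C(C)C)(C(C)C)C(C)C)cc1 | intermediate (not isolated)
9 | 3-(3-methoxyprop-1-en-2-yl)-4-{1-[4-(triisopropylsilyloxy)phenyl]ethenyl}-2,5-dihydro-1,2-oxamagnesole (cyclic alkenylmagnesium alkoxide) | C=C(c1ccc(O[Si](C(C)C)(C(C)C)C(C)C)cc1)C1=C(C(=C)COC)[Mg]OC1 | intermediate (not isolated)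
10 | (2Z)-3-iodo-4-(methoxymethyl)-2-{1-[4-(triisopropylsilyloxy)phenyl]ethenyl}penta-2,4-dien-1-ol (iodine cis to CH2OH) | OC/C(C(=C)c1ccc(O[Si](C(C)C)(C(C)C)C(C)C)cc1)=C(\I)C(=C)COC | intermediate
11 | 4-(4,4,5,5-tetramethyl-1,3,2-dioxaborolan-2-yl)phenol | CC1(C)OB(OC1(C)C)c1ccc(O)cc1 | starting material
12 | 4-(4,4,5,5-tetramethyl-1,3,2-dioxaborolan-2-yl)phenyl 2,2-dimethylpropanoate | CC(C)(C)C(=O)Oc1ccc(cc1)B1OC(C)(C)C(C)(C)O1 | intermediate
13 | 4-[(2E)-1-hydroxy-4-(methoxymethyl)-2-{1-[4-(triisopropylsilyloxy)phenyl]ethenyl}penta-2,4-dien-3-yl]phenyl 2,2-dimethylpropanoate (CH2OH cis to the pivaloyloxyphenyl ring) | OC/C(C(=C)c1ccc(O[Si](C(C)C)(C(C)C)C(C)C)cc1)=C(\c1ccc(OC(=O)C(C)(C)C)cc1)C(=C)COC | intermediate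
14 | [(2R,3R)-3-(3-methoxyprop-1-en-2-yl)-3-[4-(pivaloyloxy)phenyl]-2-{1-[4-(triisopropylsilyloxy)phenyl]ethenyl}oxiran-2-yl]methanol | C=C(c1ccc(O[Si](C(C)C)(C(C)C)C(C)C)cc1)[C@]2(CO)O[C@]2(c1ccc(OC(=O)C(C)(C)C)cc1)C(=C)COC | intermediate
15 | (2R,3S)-3-methoxy-4-(methoxymethyl)-3-[4-(pivaloyloxy)phenyl]-2-{1-[4-(triisopropylsilyloxy)phenyl]ethenyl}pent-4-ene-1,2-diol | C=C(c1ccc(O[Si](C(C)C)(C(C)C)C(C)C)cc1)[C@@](O)(CO)[C@](OC)(c1ccc(OC(=O)C(C)(C)C)cc1)C(=C)COC | intermediate
16 | (2R,3S)-2-hydroxy-3-methoxy-4-(methoxymethyl)-3-[4-(pivaloyloxy)phenyl]-2-{1-[4-(triisopropylsilyloxy)phenyl]ethenyl}pent-4-en-1-yl 4-methylbenzenesulfonate | C=C(c1ccc(O[Si](C(C)C)(C(C)C)C(C)C)cc1)[C@@](O)(COS(=O)(=O)c1ccc(C)cc1)[C@](OC)(c1ccc(OC(=O)C(C)(C)C)cc1)C(=C)COC | intermediate (not isolated)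
17 | 4-[(1S)-1-methoxy-2-(methoxymethyl)-1-[(2R)-2-{1-[4-(triisopropylsilyloxy)phenyl]ethenyl}oxiran-2-yl]prop-2-en-1-yl]phenyl 2,2-dimethylpropanoate | C=C(c1ccc(O[Si](C(C)C)(C(C)C)C(C)C)cc1)[C@@]2(CO2)[C@](OC)(c1ccc(OC(=O)C(C)(C)C)cc1)C(=C)COC | intermediate (not isolated)
18 | 4-[(1S)-1-methoxy-2-(methoxymethyl)-1-[(2R)-2-{1-[4-(triisopropylsilyloxy)phenyl]ethenyl}oxiran-2-yl]prop-2-en-1-yl]phenol | C=C(c1ccc(O[Si](C(C)C)(C(C)C)C(C)C)cc1)[C@@]2(CO2)[C@](OC)(c1ccc(O)cc1)C(=C)COC | intermediate
19 | (2R)-2-{(1S)-1-methoxy-2-(methoxymethyl)-1-[4-(triisopropylsilyloxy)phenyl]prop-2-en-1-yl}-2-{1-[4-(triisopropylsilyloxy)phenyl]ethenyl}oxirane | C=C(c1ccc(O[Si](C(C)C)(C(C)C)C(C)C)cc1)[C@@]2(CO2)[C@](OC)(c1ccc(O[Si](C(C)C)(C(C)C)C(C)C)cc1)C(=C)COC | intermediate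
20 | bis-ozonide of 19: each C=CH2 group converted into a 3,3-disubstituted 1,2,4-trioxolane ring, oxirane and C5 centre unchanged, trioxolane carbons unassigned | C1(c2ccc(O[Si](C(C)C)(C(C)C)C(C)C)cc2)(OOCO1)[C@@]3(CO3)[C@](OC)(c2ccc(O[Si](C(C)C)(C(C)C)C(C)C)cc2)C4(COC)OOCO4 | intermediate (not isolated)
21 | (1R)-1,3-dimethoxy-1-[4-(triisopropylsilyloxy)phenyl]-1-{(2R)-2-[4-(triisopropylsilyloxy)benzoyl]oxiran-2-yl}propan-2-one | O=C(c1ccc(O[Si](C(C)C)(C(C)C)C(C)C)cc1)[C@@]2(CO2)[C@](OC)(c1ccc(O[Si](C(C)C)(C(C)C)C(C)C)cc1)C(=O)COC | intermediate
22 | aldol adduct: 7-hydroxy-4,6-dimethoxy-4,7-bis[4-(triisopropylsilyloxy)phenyl]-1-oxaspiro[2.4]heptan-5-one, spiro carbon and C4 as in 23, C6 and C7 unassigned | COC1C(O)(c2ccc(O[Si](C(C)C)(C(C)C)C(C)C)cc2)[C@@]2(CO2)[C@](OC)(c2ccc(O[Si](C(C)C)(C(C)C)C(C)C)cc2)C1=O | intermediate (not isolated)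
23 | (3R,4R)-4,6-dimethoxy-4,7-bis[4-(triisopropylsilyloxy)phenyl]-1-oxaspiro[2.4]hept-6-en-5-one | COC1=C(c2ccc(O[Si](C(C)C)(C(C)C)C(C)C)cc2)[C@@]2(CO2)[C@](OC)(c2ccc(O[Si](C(C)C)(C(C)C)C(C)C)cc2)C1=O | intermediate
24 | (3R,4R)-4,7-bis(4-hydroxyphenyl)-4,6-dimethoxy-1-oxaspiro[2.4]hept-6-en-5-one | COC1=C(c2ccc(O)cc2)[C@@]2(CO2)[C@](OC)(c2ccc(O)cc2)C1=O | target

## Step count and least certain steps

Total: 14 steps. Longest linear sequence: 11 steps (steps 1, 2, 5, 7, 8, 9, 10, 11, 12, 13, 14 from 1; the count is the same from 5 through steps 3 and 4).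

Step 8 (key step). Oxygen transfer to a tetrasubstituted, cross-conjugated and crowded alkene may be slow. Long exposure to titanium would then allow titanium-assisted opening of the product at C5 by isopropanol or tartrate, and face discrimination may be lower than for less substituted allylic alcohols. Fallback: setting out from 13, the epoxidation would be run with VO(OiPr)3 and a C2-symmetric chiral bishydroxamic acid ligand with aqueous t-BuOOH in toluene at 0 °C. This is ligand-accelerated catalysis on pentavalent vanadium, which is far less Lewis acidic toward the product. The crude epoxy alcohol 14 would not be purified but quenched directly into cold methanolic CSA, so the sequence comes back to the route at 15.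

Step 5. Addition of the hindered 1-arylvinyl Grignard reagent to the magnesium alkoxide of the enynol may be slow at a temperature the enyne tolerates, so that metalation or oligomerisation of 4 competes. Fallback: setting out from 4, alkoxide-anchored trans-diboration (n-BuLi, then B2pin2, THF, heat) should give the oxaborole 3-(3-methoxyprop-1-en-2-yl)-4-(4,4,5,5-tetramethyl-1,3,2-dioxaborolan-2-yl)-1,2-oxaborol-2(5H)-ol F1, whose ring boron sits on the distal alkyne carbon cis to the CH2O arm. Suzuki coupling of this more reactive cyclic boronic hemiester with 4-iodophenyl 2,2-dimethylpropanoate F2 (from 4-iodophenol and pivaloyl chloride) should give the alkenylboronate 4-[(2E)-1-hydroxy-4-(methoxymethyl)-2-(4,4,5,5-tetramethyl-1,3,2-dioxaborolan-2-yl)penta-2,4-dien-3-yl]phenyl 2,2-dimethylpropanoate F3. A second Suzuki coupling of F3 with vinyl bromide 7 (Pd(OAc)2, SPhos, K3PO4, THF/H2O) would come back to the route at 13, bypassing 10 and 12.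

Step 9. Ionisation of the protonated oxirane to an open tertiary benzylic and allylic cation would let methanol enter from both faces and erode C5. It would also allow attack at the terminal CH2 of the C5 vinyl group (allylic transposition) or a 1,2-shift from C4. Fallback: setting out from 14, the primary hydroxyl would first be sulfonylated (TsCl, Et3N, DMAP) to the epoxy tosylate [(2R,3R)-3-(3-methoxyprop-1-en-2-yl)-3-[4-(pivaloyloxy)phenyl]-2-{1-[4-(triisopropylsilyloxy)phenyl]ethenyl}oxiran-2-yl]methyl 4-methylbenzenesulfonate F4. The sulfonate lowers the basicity of the oxirane oxygen and withdraws electron density next to C5, so opening with BF3·OEt2 in methanol at −40 °C must be more concerted. The product is hydroxy tosylate 16, where the sequence comes back to the route for the base treatment of step 10.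

Step 13. The aldol addition may stop at adduct 22 because loss of hydroxide from the hindered tertiary carbinol is slow. Prolonged base would then favour retro-aldol cleavage, attack of alkoxide or hydroxide on the oxirane, or loss of the silyl group from the ketone aryl ring, which would turn the aryl ketone into an unreactive phenoxide ketone. Fallback: setting out from 21, the enolate would be formed irreversibly with LiN(SiMe3)2 in THF at −78 °C and the aldol adduct 22 isolated after a cold quench. It would then be dehydrated under neutral conditions with Burgess reagent (or Martin sulfurane), coming back to the route at 23.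

## Further compounds

F1 | step 5 | 3-(3-methoxyprop-1-en-2-yl)-4-(4,4,5,5-tetramethyl-1,3,2-dioxaborolan-2-yl)-1,2-oxaborol-2(5H)-ol | COCC(=C)C1=C(B2OC(C)(C)C(C)(C)O2)COB1O
F2 | step 5 | 4-iodophenyl 2,2-dimethylpropanoate | CC(C)(C)C(=O)Oc1ccc(I)cc1
F3 | step 5 | 4-[(2E)-1-hydroxy-4-(methoxymethyl)-2-(4,4,5,5-tetramethyl-1,3,2-dioxaborolan-2-yl)penta-2,4-dien-3-yl]phenyl 2,2-dimethylpropanoate | OC/C(B1OC(C)(C)C(C)(C)O1)=C(\c1ccc(OC(=O)C(C)(C)C)cc1)C(=C)COC
F0 | step 8 | none | none
F4 | step 9 | [(2R,3R)-3-(3-methoxyprop-1-en-2-yl)-3-[4-(pivaloyloxy)phenyl]-2-{1-[4-(triisopropylsilyloxy)phenyl]ethenyl}oxiran-2-yl]methyl 4-methylbenzenesulfonate | C=C(c1ccc(O[Si](C(C)C)(C(C)C)C(C)C)cc1)[C@]2(COS(=O)(=O)c1ccc(C)cc1)O[C@]2(c1ccc(OC(=O)C(C)(C)C)cc1)C(=C)COC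
F0 | step 13 | none | none
A1 | alternative 1 | (6S)-2,6-dimethoxy-3,6-bis[4-(prop-2-en-1-yloxy)phenyl]cyclohex-2-ene-1,4,5-trione | COC1=C(c2ccc(OCC=C)cc2)C(=O)C(=O)[C@](OC)(c2ccc(OCC=C)cc2)C1=O
A2 | alternative 1 | methyl 1-hydroxy-3,5-dimethoxy-4-oxo-2,5-bis[4-(prop-2-en-1-yloxy)phenyl]cyclopent-2-ene-1-carboxylate | COC1=C(c2ccc(OCC=C)cc2)[C@@](O)(C(=O)OC)[C@](OC)(c2ccc(OCC=C)cc2)C1=O
A3 | alternative 2 | 1-[4-(tert-butyldimethylsilyloxy)phenyl]-1-diazo-3-methoxypropan-2-one | COCC(=O)C(=[N+]=[N-])c1ccc(O[Si](C)(C)C(C)(C)C)cc1
A4 | alternative 2 | 1-[4-(tert-butyldimethylsilyloxy)phenyl]-3-chloropropane-1,2-dione | O=C(CCl)C(=O)c1ccc(O[Si](C)(C)C(C)(C)C)cc1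
A5 | alternative 2 | 2-(chloromethyl)-2-hydroxy-3,5-dimethoxy-1,3-bis[4-(tert-butyldimethylsilyloxy)phenyl]pentane-1,4-dione | O=C(c1ccc(O[Si](C)(C)C(C)(C)C)cc1)[C@@](O)(CCl)[C@](OC)(c1ccc(O[Si](C)(C)C(C)(C)C)cc1)C(=O)COC
A6 | alternative 3 | tert-butyl[4-(methoxyethynyl)phenoxy]dimethylsilane | COC#Cc1ccc(O[Si](C)(C)C(C)(C)C)cc1
A7 | alternative 3 | propa-1,2-diene (allene) | C=C=C
A8 | alternative 3 | 3-[4-(tert-butyldimethylsilyloxy)phenyl]-2-methoxy-4-methylidenecyclopent-2-en-1-one | COC1=C(c2ccc(O[Si](C)(C)C(C)(C)C)cc2)C(=C)CC1=O
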